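**Plan**

1. Numbering: ring C1 (C=O), C2=C3, C4 (CHOH), C5 (quaternary C–OH); C1' is the side-chain carbinol. The retrosynthesis removes the C2=C3 unsaturation and the cis-4,5-diol (back to a C4=C5 alkene), then cuts the ring bonds C2–C3 and C4–C5 together in a (3+2) sense.
2. Enabling feature: in the five-membered ring the C1 carbonyl lies between C2 and the oxygen-bearing C5. C5–C1–C2 can therefore be a 1,2-diketone with a nucleophilic C2 methyl and an electrophilic C5 carbonyl, and C3–C4 a vinylphosphonium salt (acceptor at C3, latent ylide at C4).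
3. Forward: heptadecanoyl chloride and 1-(trimethylsilyl)propyne give an ynone; transfer hydrogenation, silylation and alkyne oxidation give the C20 1,2-diketone (C16 chain, C1', C5, C1, C2 in line).
4. One Michael/Wittig (3+2) annulation closes the only ring as a 2-substituted cyclopent-2-enone (C2–C3 and C4=C5 formed; phosphorus leaves as Ph3P=O).
5. Stereochemistry: C1' comes from the catalyst-controlled ketone reduction. C4 and C5 come together from one syn-dihydroxylation of C4=C5 on the face anti to the C1' silyloxy group (cis-diol by mechanism).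
6. Finish: acetonide on the cis-diol, Saegusa–Ito desaturation to C2=C3, one acidic deprotection.

Key step: step 5

**Route**

Step 1
Reactants: 1 heptadecanoyl chloride; 2 1-(trimethylsilyl)propyne
Product: 3 icos-2-yn-4-one
Conditions: AlCl3 (1.1 equiv), CH2Cl2, 0 °C
Reagents that add atoms: none
Why: Friedel–Crafts-type ipso acylation of an alkynylsilane: the acylium ion attacks the silicon-bearing alkyne carbon because the developing vinyl cation is β to silicon, and loss of the silyl group gives the ynone without isomerisation.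

Step 2
Reactants: 3 icos-2-yn-4-one
Product: 4 (4S)-icos-2-yn-4-ol
Conditions: RuCl[(S,S)-TsDPEN](p-cymene) (1 mol %), i-PrOH, rt
Reagents that add atoms: none
Why: Noyori asymmetric transfer hydrogenation of an alkynyl ketone, in which the alkyne takes the place of the aryl group of an aryl ketone in the transition state, should set C1' with the (S) configuration through the (S,S)-configured ligand.

Step 3
Reactants: 4 (4S)-icos-2-yn-4-ol
Product: 5 tert-butyl{[(4S)-icos-2-yn-4-yl]oxy}dimethylsilane
Conditions: TBSCl, imidazole, DMF, rt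
Reagents that add atoms: tert-butyldimethylsilyl chloride, CC(C)(C)[Si](C)(C)Cl
Why: Silyl ether formation (silylation of a secondary alcohol) installs a bulky, non-chelating group on the C1' oxygen that survives oxidation and base and later steers the dihydroxylation.

Step 4
Reactants: 5 tert-butyl{[(4S)-icos-2-yn-4-yl]oxy}dimethylsilane
Product: 6 (4S)-4-[(tert-butyldimethylsilyl)oxy]icosane-2,3-dione
Conditions: RuCl3·xH2O (2 mol %), NaIO4 (2.5 equiv), NaHCO3, MgSO4, EtOAc/MeCN/H2O, 0 °C
Reagents that add atoms: sodium periodate, [Na+].[O-]I(=O)(=O)=O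
Why: Ruthenium tetroxide oxidation of an internal alkyne to a 1,2-diketone, with the oxidant made catalytically from RuCl3 and periodate under buffered biphasic conditions, converts C5≡C1 into the two carbonyl groups without touching the silyl ether or the C1' centre.

Step 5
Reactants: 6 (4S)-4-[(tert-butyldimethylsilyl)oxy]icosane-2,3-dione; 7 vinyltriphenylphosphonium bromide
Product: 10 2-[(1S)-1-[(tert-butyldimethylsilyl)oxy]heptadecyl]cyclopent-2-en-1-one, via lithium enolate 8 (not isolated), via phosphorus ylide 9 (not isolated)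
Conditions: LiHMDS (1.05 equiv), THF, −78 °C; then 7, THF/DMF, −78 °C to rt
Reagents that add atoms: none
Why: Proposed new method: the kinetic C2 methyl enolate 8 of diketone 6 adds in a Michael reaction to the vinylphosphonium salt 7 (C2–C3 bond) to give ylide 9, whose carbon C4 then attacks the C5 carbonyl in an intramolecular Wittig reaction (C4=C5 bond, Ph3P=O lost), so that the cyclopentenone ring closes by a 5-exo-trig attack on C5 while attack on C1 would need a four-membered ring. The closest known reaction type is the Michael/intramolecular Wittig annulation of keto-substituted stabilised carbanions, enolates and alkoxides with vinyltriphenylphosphonium salts, which gives cyclopentenes and five-membered heterocycles; new here is the methyl enolate of an α-diketone, whose Michael adduct is still C–H acidic at C2. Proton transfer from C2 to the ylide carbon is expected to be reversible, and the irreversible olefination of the highly electrophilic 1,2-dicarbonyl carbon C5 should drain this equilibrium towards 10. No stereocentre is formed in the step. The step needs regioselective enolisation and C- rather than O-attack: the unhindered methyl group is deprotonated faster than the tertiary, silyloxy-bearing C1'–H (so C1' is not epimerised), and the soft phosphonium acceptor favours reaction at carbon.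

Step 6
Reactants: 10 2-[(1S)-1-[(tert-butyldimethylsilyl)oxy]heptadecyl]cyclopent-2-en-1-one
Product: 11 (2R,3S)-2-[(1S)-1-[(tert-butyldimethylsilyl)oxy]heptadecyl]-2,3-dihydroxycyclopentan-1-one
Conditions: OsO4 (5 mol %), NMO (1.5 equiv), acetone/H2O, 0 °C to rt
Reagents that add atoms: N-methylmorpholine N-oxide, C[N+]1([O-])CCOCC1; water, O
Why: Upjohn dihydroxylation delivers both oxygens to one face of C4=C5 (cis-diol by the syn mechanism), and that face should be the one anti to the allylic C1' silyloxy group (empirical rule for osmylation of allylic ethers, hydrogen outside and alkoxy inside), which sets C4 and C5 together in the required sense relative to C1'.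

Step 7
Reactants: 11 (2R,3S)-2-[(1S)-1-[(tert-butyldimethylsilyl)oxy]heptadecyl]-2,3-dihydroxycyclopentan-1-one
Product: 12 (3aR,6aS)-3a-[(1S)-1-[(tert-butyldimethylsilyl)oxy]heptadecyl]-2,2-dimethyltetrahydro-4H-cyclopenta[d][1,3]dioxol-4-one
Conditions: 2,2-dimethoxypropane, PPTS (cat.), CH2Cl2, rt
Reagents that add atoms: 2,2-dimethoxypropane, COC(C)(C)OC
Why: Acid-catalysed acetal exchange (acetonide formation) closes a cis-fused five-membered isopropylidene acetal over the C4 and C5 hydroxyls and so protects both, the tertiary one included, for the enolisation that follows.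

Step 8
Reactants: 12 (3aR,6aS)-3a-[(1S)-1-[(tert-butyldimethylsilyl)oxy]heptadecyl]-2,2-dimethyltetrahydro-4H-cyclopenta[d][1,3]dioxol-4-one
Product: 14 (3aR,6aS)-3a-[(1S)-1-[(tert-butyldimethylsilyl)oxy]heptadecyl]-2,2-dimethyl-3a,6a-dihydro-4H-cyclopenta[d][1,3]dioxol-4-one, via silyl enol ether 13 (not isolated)
Conditions: TMSOTf, Et3N, CH2Cl2, 0 °C; then Pd(OAc)2 (1.1 equiv), MeCN, rt
Reagents that add atoms: none
Why: Saegusa–Ito oxidation: the ketone can enolise only towards C2 because C5 is quaternary, so soft enolisation gives the C1=C2 silyl enol ether 13, and divalent palladium then forms the C2=C3 enone by β-hydride elimination from C3 without touching a stereocentre.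

Step 9
Reactants: 14 (3aR,6aS)-3a-[(1S)-1-[(tert-butyldimethylsilyl)oxy]heptadecyl]-2,2-dimethyl-3a,6a-dihydro-4H-cyclopenta[d][1,3]dioxol-4-one
Product: 15 (4S,5S)-4,5-dihydroxy-5-[(1S)-1-hydroxyheptadecyl]cyclopent-2-en-1-one
Conditions: TFA/H2O (4:1), 0 °C to rt
Reagents that add atoms: none
Why: Acid-catalysed acetal hydrolysis and desilylation in one operation free the three hydroxyls, and acid is chosen because the product, a β-hydroxy ketone with a quaternary α-carbon, is prone to retro-aldol cleavage only under base.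

**Compound list**

1 | heptadecanoyl chloride | CCCCCCCCCCCCCCCCC(=O)Cl | starting material
2 | 1-(trimethylsilyl)propyne | CC#C[Si](C)(C)C | starting material
3 | icos-2-yn-4-one | CCCCCCCCCCCCCCCCC(=O)C#CC | intermediate
4 | (4S)-icos-2-yn-4-ol | CCCCCCCCCCCCCCCC[C@H](O)C#CC | intermediate
5 | tert-butyl{[(4S)-icos-2-yn-4-yl]oxy}dimethylsilane | CCCCCCCCCCCCCCCC[C@H](O[Si](C)(C)C(C)(C)C)C#CC | intermediate
6 | (4S)-4-[(tert-butyldimethylsilyl)oxy]icosane-2,3-dione | CCCCCCCCCCCCCCCC[C@H](O[Si](C)(C)C(C)(C)C)C(=O)C(C)=O | intermediate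
7 | vinyltriphenylphosphonium bromide | C=C[P+](c1ccccc1)(c1ccccc1)c1ccccc1.[Br-] | starting material
8 | lithium (4S)-4-[(tert-butyldimethylsilyl)oxy]-3-oxoicos-1-en-2-olate (C2 methyl enolate of 6) | CCCCCCCCCCCCCCCC[C@H](O[Si](C)(C)C(C)(C)C)C(=O)C([O-])=C.[Li+] | intermediate
9 | (7S)-7-[(tert-butyldimethylsilyl)oxy]-1-(triphenyl-λ5-phosphanylidene)tricosane-5,6-dione (ylide at C4) | CCCCCCCCCCCCCCCC[C@H](O[Si](C)(C)C(C)(C)C)C(=O)C(=O)CCC=P(c1ccccc1)(c1ccccc1)c1ccccc1 | intermediate
10 | 2-[(1S)-1-[(tert-butyldimethylsilyl)oxy]heptadecyl]cyclopent-2-en-1-one | CCCCCCCCCCCCCCCC[C@H](O[Si](C)(C)C(C)(C)C)C1=CCCC1=O | intermediate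
11 | (2R,3S)-2-[(1S)-1-[(tert-butyldimethylsilyl)oxy]heptadecyl]-2,3-dihydroxycyclopentan-1-one | CCCCCCCCCCCCCCCC[C@H](O[Si](C)(C)C(C)(C)C)[C@@]1(O)C(=O)CC[C@@H]1O | intermediate
12 | (3aR,6aS)-3a-[(1S)-1-[(tert-butyldimethylsilyl)oxy]heptadecyl]-2,2-dimethyltetrahydro-4H-cyclopenta[d][1,3]dioxol-4-one | CCCCCCCCCCCCCCCC[C@H](O[Si](C)(C)C(C)(C)C)[C@@]1(OC(C)(C)O2)C(=O)CC[C@@H]12 | intermediate
13 | tert-butyl{[(1S)-1-[(3aR,6aS)-2,2-dimethyl-4-[(trimethylsilyl)oxy]-6,6a-dihydro-3aH-cyclopenta[d][1,3]dioxol-3a-yl]heptadecyl]oxy}dimethylsilane (C1=C2 trimethylsilyl enol ether of 12) | CCCCCCCCCCCCCCCC[C@H](O[Si](C)(C)C(C)(C)C)[C@@]1(OC(C)(C)O2)C(O[Si](C)(C)C)=CC[C@@H]12 | intermediate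
14 | (3aR,6aS)-3a-[(1S)-1-[(tert-butyldimethylsilyl)oxy]heptadecyl]-2,2-dimethyl-3a,6a-dihydro-4H-cyclopenta[d][1,3]dioxol-4-one | CCCCCCCCCCCCCCCC[C@H](O[Si](C)(C)C(C)(C)C)[C@@]1(OC(C)(C)O2)C(=O)C=C[C@@H]12 | intermediate
15 | (4S,5S)-4,5-dihydroxy-5-[(1S)-1-hydroxyheptadecyl]cyclopent-2-en-1-one | CCCCCCCCCCCCCCCC[C@H](O)[C@@]1(O)C(=O)C=C[C@@H]1O | target

**Totals**

Total step count: 9. Longest linear sequence: 9 steps (1 to 15).

**Steps most likely to fail**

Step 5 (carries the new-method label). What may go wrong: O- instead of C-attack of the diketone enolate on the phosphonium salt, quenching of the ylide by proton transfer before ring closure, or base-induced epimerisation at C1'. The fallback uses known chemistry, sets out from 1 and returns at 10; the ring is taken ready-made and only the C5–C1' bond is formed. Compound 1 is converted with N,O-dimethylhydroxylamine hydrochloride and pyridine into N-methoxy-N-methylheptadecanamide F1. 6-Bromo-1,4-dioxaspiro[4.4]non-6-ene (the ethylene ketal of 2-bromocyclopent-2-enone) is lithiated with n-BuLi in THF at −78 °C and acylated with F1 (Weinreb ketone synthesis) to give 1-(1,4-dioxaspiro[4.4]non-6-en-6-yl)heptadecan-1-one F2. Corey–Bakshi–Shibata reduction with (R)-2-methyl-CBS-oxazaborolidine and BH3·SMe2, the alkenyl group acting as the large substituent, should give (1S)-1-(1,4-dioxaspiro[4.4]non-6-en-6-yl)heptadecan-1-ol F3. Silylation (TBSCl, imidazole) gives tert-butyl{[(1S)-1-(1,4-dioxaspiro[4.4]non-6-en-6-yl)heptadecyl]oxy}dimethylsilane F4, and mild ketal hydrolysis (PPTS, wet acetone) returns 10.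

Step 6. What may go wrong: poor facial selectivity of the osmylation, since the C1' silyloxy group is the only control element, or sluggish osmylation of the electron-poor enone. The fallback sets out from 1 and returns at 15; it replaces acyclic control by ring-fusion control. Reduction of 1 with LiAlH(O-t-Bu)3 in THF at −78 °C gives heptadecanal F5. The lithium enolate (LDA, THF, −78 °C) of (3aS,6aS)-2,2-dimethyl-3a,6a-dihydro-4H-cyclopenta[d][1,3]dioxol-4-one, a known enantiopure enone from the carbohydrate chiral pool, is added to F5 in an aldol reaction. The cis-fused acetonide should force the aldehyde onto the face anti to the C4 oxygen, which fixes C5, and a closed chair-like transition state with the chain equatorial should favour the (1'S) carbinol. This gives (3aS,6aS)-3a-[(1S)-1-hydroxyheptadecyl]-2,2-dimethyl-3a,6a-dihydro-4H-cyclopenta[d][1,3]dioxol-4-one F6. Aqueous TFA then removes the acetonide and gives 15.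

Step 4. What may go wrong: over-oxidation with cleavage of the C1–C5 bond, or loss of the silyl ether in the oxidising medium. The fallback sets out from 5 and returns at 6; it reaches the diketone stepwise through a diol. Lindlar semihydrogenation (H2, Pd/CaCO3 poisoned with Pb(OAc)2, quinoline) gives tert-butyl{[(2Z,4S)-icos-2-en-4-yl]oxy}dimethylsilane F7. Upjohn dihydroxylation gives (4S)-4-[(tert-butyldimethylsilyl)oxy]icosane-2,3-diol F8 as a mixture of diastereomers, which is of no consequence. Double Swern oxidation ((COCl)2, DMSO, then Et3N, −78 °C) of the diol gives 6.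

**Further compounds**

F1 | step 5 | N-methoxy-N-methylheptadecanamide | CCCCCCCCCCCCCCCCC(=O)N(C)OC
F2 | step 5 | 1-(1,4-dioxaspiro[4.4]non-6-en-6-yl)heptadecan-1-one | CCCCCCCCCCCCCCCCC(=O)C1=CCCC12OCCO2
F3 | step 5 | (1S)-1-(1,4-dioxaspiro[4.4]non-6-en-6-yl)heptadecan-1-ol | CCCCCCCCCCCCCCCC[C@H](O)C1=CCCC12OCCO2
F4 | step 5 | tert-butyl{[(1S)-1-(1,4-dioxaspiro[4.4]non-6-en-6-yl)heptadecyl]oxy}dimethylsilane | CCCCCCCCCCCCCCCC[C@H](O[Si](C)(C)C(C)(C)C)C1=CCCC12OCCO2
F5 | step 6 | heptadecanal | CCCCCCCCCCCCCCCCC=O
F6 | step 6 | (3aS,6aS)-3a-[(1S)-1-hydroxyheptadecyl]-2,2-dimethyl-3a,6a-dihydro-4H-cyclopenta[d][1,3]dioxol-4-one | CCCCCCCCCCCCCCCC[C@H](O)[C@@]1(OC(C)(C)O2)C(=O)C=C[C@@H]12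
F7 | step 4 | tert-butyl{[(2Z,4S)-icos-2-en-4-yl]oxy}dimethylsilane | CCCCCCCCCCCCCCCC[C@H](O[Si](C)(C)C(C)(C)C)/C=C\C
F8 | step 4 | (4S)-4-[(tert-butyldimethylsilyl)oxy]icosane-2,3-diol (mixture of diastereomers at C2 and C3) | CCCCCCCCCCCCCCCC[C@H](O[Si](C)(C)C(C)(C)C)C(O)C(C)O
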